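## The problem

The target 27, [(1S,2S,3R,4R)-3-(benzoyloxy)-1,2,4-trihydroxy-6-oxocyclohexyl]methyl benzoate, is a single cyclohexane ring carrying seven carbons, numbered here C1 (quaternary carbinol bearing C7H2OBz), C2 (ketone), C3 (methylene), C4 (CHOH), C5 (CHOBz) and C6 (CHOH). Four contiguous stereocentres must be set, C1 (S), C6 (S), C5 (R) and C4 (R); in the favoured chair the C1 and C4 hydroxyls are axial and C7, the C5 benzoate and the C6 hydroxyl are equatorial, so that O4/O5 are cis, O5/O6 trans and O6/O1 cis. The three secondary centres can steer the quaternary one only through the chair they impose, so C1 is best created last, on a ring whose conformation is already fixed. The molecule is fragile: C2=O/C3H2/C4–OH is a β-hydroxy ketone that dehydrates to the cyclohexenone, C1–OH/C2=O is a tertiary α-ketol, and both benzoates sit next to free hydroxyls to which they can migrate. The ketone must therefore appear late and meet neither strong base nor hot acid. The enabling feature is that O4, O5, O6 and the C3 methylene reproduce O2, O1, O6 and a deoxygenated C3 of myo-inositol 1 in its 1D numbering (target C1–C6 = inositol C5, C4, C3, C2, C1, C6). C1 is then the carbonyl of an inosose flanked by two equatorial ethers, and an equatorial methylene transfer to it places C7 and the axial C1 oxygen as 27 requires.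

## Retrosynthesis

**27 ⇒ 26 ⇒ 24 + 25.** The last bond removed is the O6–benzyl bond of 26, because hydrogenolysis is neutral and is the gentlest way to finish a β-hydroxy ketone. The C5–O acyl bond is cut next, back to the cis-diol 24 and benzoyl chloride 25. Carrying this ester through earlier steps is excluded because esters react with the ylide of the key step. The forward reaction must acylate the equatorial hydroxyl of a cis-1,2-diol in preference to the axial one, without base-induced elimination.

**24 ⇒ 23 ⇒ 22 ⇒ 21.** The O4/O5 acetonide is restored to give 23, the C2 carbonyl is taken back to the secondary alcohol of diol 22, and this to the silyl ether 21. Making the ketone while O4 is still tied in the acetonide means it never has a free β-hydroxyl during oxidation. The silyl ether marks O2 as different from the benzyl-protected O6 and comes off without touching benzoates. The oxidation must spare the adjacent tertiary hydroxyl and not cleave the 1,2-diol.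

**21 ⇒ 19 + 20.** The C7–O ester bond is cut to the spiro-epoxide 19 and benzoic acid 20. One opening delivers the primary benzoate and the tertiary hydroxyl together; a diol followed by selective acylation would cost a step. The forward reaction must be an SN2 attack at the unsubstituted carbon, so that the C1–O bond and its configuration are untouched.

**19 ⇒ 15 + 17 (from 16).** This is the key disconnection: the C1–C7 bond and the oxirane C7–O bond are cut, giving the protected deoxyinosose 15 and dimethylsulfoxonium methylide 17, made from trimethylsulfoxonium iodide 16. Cutting a ring bond at C1 instead would discard the cyclitol pool. Olefination followed by oxidation would take two steps with less predictable facial control. Irreversible methylene donors tend to attack axially, so the reversible sulfoxonium reagent is chosen. The precursor has no quaternary centre and only pool-derived stereocentres. The forward step must deliver the methylene equatorially and must not enolise the ketone.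

**15 ⇒ 14 ⇒ 12 + 13.** The C1 carbonyl is taken back to the O5 alcohol 14, and the silyl ether to the 4,5-diol 12 and the silyl chloride 13. A bulky silyl group is preferred to a benzyl-type ether at O4 because steric differentiation (O4 next to a methylene, O5 between two oxygenated carbons) is more reliable for silylation than for alkylation. A diphenyl-tert-butylsilyl group is chosen because it also survives aqueous acid, which keeps a second end-game order open.

**12 ⇒ 11 ⇒ 9 + 10.** The diol comes from the diketal 11 by hydrolysis of the strained trans-fused ketal only. The benzyl ether is cut to the alcohol 9 and benzyl bromide 10. No selectivity is asked of the benzylation, as 9 has a single hydroxyl.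

**9 ⇒ 8 ⇒ 6 + 7.** The enantiopure alcohol is traced to its camphanate 8, and this to the racemic alcohol 6 and (1S)-camphanic chloride 7. Resolution is placed where the substrate has one hydroxyl, so only two esters form. The cost is two steps and half of the material.

**6 ⇒ 5 ⇒ 3 + 4.** The C3–H bond is traced to a C3–O bond by radical deoxygenation of the thionocarbonate 5, made from the diol 3 and the chlorothionoformate 4. The forward acylation must select O3 over O6; O3 lies beside the axial ketal oxygen and is the more reactive hydroxyl of this diol.

**3 ⇒ 1 + 2.** The two isopropylidene ketals are cut to myo-inositol 1 and 2,2-dimethoxypropane 2. This single step masks four of the six hydroxyls and exposes exactly the two that must be treated differently.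

## Roads not taken

Alternative 1: The ring C1–O and C2–O bonds are cut back to an arene. In the forward direction benzoic acid A2 would be dihydroxylated at its ipso and ortho carbons by whole cells expressing benzoate 1,2-dioxygenase, giving the diene diol acid A1.

- Merits: one enzymatic step supplies all seven carbons, the quaternary centre and the absolute configuration from the commodity arene A2, with no resolution.
- Weak points: A1 has the C1 configuration of 27 only if its secondary carbinol is read as the future C2 ketone. The C6 hydroxyl must then be introduced on the diene, cis to the tertiary hydroxyl. The C5 oxygen must go in trans to it and the C4 hydroxyl cis to C5, all by substrate control on two similar alkenes. The C3H2/C4–OH unit would have to come from conjugate hydration of an enone, the reverse of the dehydration that threatens 27, with no assured facial control. A1 also rearomatises readily under acid, and fermentation capacity is needed.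
- Comparison: this road is clearly better in the number of steps to the quaternary centre and in needing no resolution. The chosen plan sets against it that C4, C5, C6 and the methylene come from the pool, and that only one stereocentre is created, by a reaction whose facial preference is predictable.

Alternative 2: The C2–C3 ring bond is cut. D-mannose A5 would be elaborated, by chain branching and ring opening, into the iodo aldehyde A4. The primary C3 radical generated from A4 with Bu3SnH would add to the C2 aldehyde in a 6-exo-trig closure to give the protected cyclohexanol A3.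

- Merits: the chiral pool is enantiopure, C4–C6 and both benzoates are in place before ring closure, and the configuration of the new carbinol in A3 is irrelevant because it is oxidised.
- Weak points: the quaternary, hydroxymethyl-branched C1 must be built stereoselectively on the sugar. Reaching the silyl/benzoate/acetonide pattern of A4 from A5 requires extensive hydroxyl differentiation. Radical addition to a carbonyl is reversible through β-scission of the alkoxy radical, so simple reduction of the iodide competes.
- Comparison: this road is better in needing no resolution and equal in leaving only mild steps after ring formation. The chosen plan sets against it a polar, well-understood key step and a pool that already contains the carbocycle, so no ring-forming step can fail.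

Alternative 3: The C2–O bond is cut. The achiral p-quinol A7 would add through its tertiary hydroxyl to acetaldehyde A8, and the hemiacetal oxygen would then add to one of the two enone arms under a chiral Brønsted acid catalyst, giving the cis-fused dioxolane enone A6.

- Merits: it is catalytic and enantioselective from a dearomatised arene, it sets C1, and it delivers the C2 oxygen and the C3 methylene directly; acetalisation/oxa-Michael desymmetrisation of p-quinols is a known reaction class.
- Weak points: three stereocentres (C4, C5, C6) remain to be set by substrate control on A6. The C4 carbonyl must be reduced to the axial alcohol. The C5=C6 alkene must become a trans-dioxygenated pair with O6 cis to O1, which needs an epoxidation anti to the dioxolane and a regioselective opening at C6. The acetal must finally be removed and C2 oxidised in a molecule that by then holds the sensitive hydroxyl pattern.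
- Comparison: this road is better in being catalytic and asymmetric, with a short route to the C1–C3 portion. The chosen plan sets against it the secure relative configuration of C4–C6 and an end game in which only one hydroxyl is oxidised.

Key step: step 10

Remark on the chemistry: the racemates 3, 5 and 6 are drawn as the enantiomer that is carried on after the resolution. Intermediates 3–15 carry 1D-myo-inositol locants, and later compounds the target numbering C1–C7.

## Route

Step 1
Reactants: 1 myo-inositol; 2 2,2-dimethoxypropane
Product: 3 (±)-1,2:4,5-di-O-isopropylidene-myo-inositol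
Conditions: TsOH·H2O (cat.), DMF, 100 °C; Et3N; crystallisation
Reagents that add atoms: 2,2-dimethoxypropane, COC(C)(C)OC
Why: Acid-catalysed transketalisation bridges the cis-1,2-diol and one trans-diol; the 1,2:4,5-isomer is the least soluble diketal and should be obtained by crystallisation. No stereocentre is created; the product is racemic.

Step 2
Reactants: 3 (±)-1,2:4,5-di-O-isopropylidene-myo-inositol; 4 O-phenyl chlorothionoformate
Product: 5 (±)-3-O-(phenoxythiocarbonyl)-1,2:4,5-di-O-isopropylidene-myo-inositol
Conditions: pyridine, DMAP (cat.), CH2Cl2, 0 °C
Reagents that add atoms: O-phenyl chlorothionoformate, S=C(Cl)Oc1ccccc1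
Why: Regioselective thioacylation: O3 is equatorial beside the axial ketal oxygen O2 and is the more nucleophilic hydroxyl of this diol (the known site of its mono-acylation and mono-alkylation), whereas O6 lies between two equatorial ketal oxygens.

Step 3
Reactants: 5 (±)-3-O-(phenoxythiocarbonyl)-1,2:4,5-di-O-isopropylidene-myo-inositol
Product: 6 (±)-3-deoxy-1,2:4,5-di-O-isopropylidene-myo-inositol
Conditions: Bu3SnH, AIBN (cat.), toluene, 100 °C
Reagents that add atoms: none
Why: Barton–McCombie deoxygenation: the stannyl radical adds to C=S, β-scission gives the secondary C3 radical, and this abstracts hydrogen from Bu3SnH. The free O6 hydroxyl and both ketals are inert, and C3 ceases to be a stereocentre.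

Step 4
Reactants: 6 (±)-3-deoxy-1,2:4,5-di-O-isopropylidene-myo-inositol; 7 (1S)-(−)-camphanic chloride
Product: 8 1D-6-O-[(1S)-camphanoyl]-3-deoxy-1,2:4,5-di-O-isopropylidene-myo-inositol (single diastereomer)
Conditions: Et3N, DMAP (cat.), CH2Cl2, 0 °C → rt; separation of the two diastereomeric esters by crystallisation or chromatography
Reagents that add atoms: (1S)-(−)-camphanic chloride, ClC(=O)[C@@]12CC[C@@](C)(C(=O)O1)C2(C)C
Why: Classical resolution through diastereomeric esters: the single hydroxyl of the racemate is acylated and the two camphanates are separated. The ester of the 1D alcohol is carried on, and its configuration can be secured by X-ray analysis with the camphanoyl group as internal reference.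

Step 5
Reactants: 8 1D-6-O-[(1S)-camphanoyl]-3-deoxy-1,2:4,5-di-O-isopropylidene-myo-inositol
Product: 9 1D-3-deoxy-1,2:4,5-di-O-isopropylidene-myo-inositol
Conditions: NaOMe (cat.), MeOH, 40 °C
Reagents that add atoms: none
Why: Zemplén transesterification removes the auxiliary as its methyl ester; the ketals are stable to methoxide and no stereocentre is touched.

Step 6
Reactants: 9 1D-3-deoxy-1,2:4,5-di-O-isopropylidene-myo-inositol; 10 benzyl bromide
Product: 11 1D-6-O-benzyl-3-deoxy-1,2:4,5-di-O-isopropylidene-myo-inositol
Conditions: NaH, Bu4NI (cat.), DMF, 0 °C → rt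
Reagents that add atoms: benzyl bromide, BrCc1ccccc1
Why: Williamson etherification of the only hydroxyl; the benzyl ether withstands every later step up to the final hydrogenolysis.

Step 7
Reactants: 11 1D-6-O-benzyl-3-deoxy-1,2:4,5-di-O-isopropylidene-myo-inositol
Product: 12 1D-6-O-benzyl-3-deoxy-1,2-O-isopropylidene-myo-inositol (4,5-diol)
Conditions: AcOH/H2O (4:1), rt
Reagents that add atoms: none
Why: Selective acetal hydrolysis: the trans-fused dioxolane on O4/O5 is strained and hydrolyses much faster than the cis-fused one on O1/O2, a selectivity long used with inositol diketals.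

Step 8
Reactants: 12 1D-6-O-benzyl-3-deoxy-1,2-O-isopropylidene-myo-inositol; 13 tert-butyl(chloro)diphenylsilane
Product: 14 1D-6-O-benzyl-4-O-(tert-butyldiphenylsilyl)-3-deoxy-1,2-O-isopropylidene-myo-inositol
Conditions: imidazole, DMF, rt
Reagents that add atoms: tert-butyl(chloro)diphenylsilane, CC(C)(C)[Si](Cl)(c1ccccc1)c1ccccc1
Why: Sterically controlled monosilylation: O4 has a methylene neighbour, while O5 lies between two oxygenated carbons (C4 and C6–OBn), so the bulky silyl chloride should react at O4 only.

Step 9
Reactants: 14 1D-6-O-benzyl-4-O-(tert-butyldiphenylsilyl)-3-deoxy-1,2-O-isopropylidene-myo-inositol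
Product: 15 protected deoxyinosose (5-ketone of 14; target C1 carbonyl, C2–OTBDPS and C6–OBn equatorial, C4/C5 acetonide)
Conditions: Dess–Martin periodinane, CH2Cl2, rt
Reagents that add atoms: none
Why: Dess–Martin oxidation of the remaining secondary alcohol under base-free conditions, which avoids the β-elimination that inososes undergo with amine bases; both α-centres keep their equatorial ethers.

Step 10
Reactants: 15 protected deoxyinosose; 16 trimethylsulfoxonium iodide
Product: 19 C1 spiro-epoxide (C7 equatorial; oxirane oxygen axial), via dimethylsulfoxonium methylide 17 (not isolated), via sulfoxonium betaine 18 (not isolated)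
Conditions: NaH, DMSO, rt (ylide formation); then 15 in THF, rt
Reagents that add atoms: trimethylsulfoxonium iodide, C[S+](C)(C)=O.[I-] (transfers CH2 through ylide 17)
Why: Corey–Chaykovsky epoxidation: NaH deprotonates 16 to the ylide 17, whose carbon adds to the C1 carbonyl of 15 to give the betaine 18; the alkoxide then displaces DMSO in a 3-exo-tet closure that forms the oxirane (C1–C7, then O–C7). The closest known reaction type is the epoxidation of conformationally biased cyclohexanones and protected inososes with dimethylsulfoxonium methylide, which delivers the methylene equatorially. Ketone 15 sits in the chair in which the C2 and C6 ethers and C5–O are equatorial and only C4–O is axial; the other chair would carry three axial oxygens. Addition of the stabilised ylide is reversible and ring closure is slow, so the product derives from the more stable betaine, in which the bulky CH2S(O)Me2 group is equatorial and free of 1,3-diaxial contacts with the axial hydrogens on C3 and C5; this fixes the only new stereocentre, C1, with C7 equatorial and oxygen axial, cis to O6. The step needs facial selectivity at C1 and preference for addition over enolisation. The latter rests on the low basicity of the ylide, on the absence of a leaving group β to a C2-side enolate, and on the equatorial, ring-bound C5–O bond, which is poorly aligned for E1cB loss from a C6-side enolate. One equivalent of ylide at room temperature avoids homologation of the epoxide to an oxetane.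

Step 11
Reactants: 19 spiro-epoxide; 20 benzoic acid
Product: 21 C7 benzoate with free axial tertiary C1 hydroxyl (C2–OTBDPS, C4/C5 acetonide, C6–OBn)
Conditions: PhCO2H, PhCO2Cs (cat.), DMF, 80 °C
Reagents that add atoms: benzoic acid, O=C(O)c1ccccc1
Why: SN2 opening of a 2,2-disubstituted epoxide by carboxylate at its unsubstituted carbon C7; the C1–O bond is not broken, so the axial tertiary hydroxyl keeps its configuration. The acid buffer protonates the alkoxide before silyl or acyl shifts can occur.

Step 12
Reactants: 21 C7 benzoate silyl ether
Product: 22 C1,C2-diol (C7–OBz, C4/C5 acetonide, C6–OBn)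
Conditions: HF·pyridine, THF/pyridine, 0 °C → rt
Reagents that add atoms: none
Why: Desilylation with buffered fluoride under non-basic conditions, so the primary benzoate does not migrate; acetonide and benzyl ether are retained.

Step 13
Reactants: 22 C1,C2-diol
Product: 23 α-ketol (C2 ketone, tertiary C1–OH, C4/C5 acetonide, C6–OBn, C7–OBz)
Conditions: IBX, DMSO, rt
Reagents that add atoms: none
Why: IBX oxidises the secondary alcohol of a secondary/tertiary 1,2-diol to the α-ketol without C–C cleavage. O4 is still tied in the acetonide, so the new ketone has no free β-hydroxyl and meets no base.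

Step 14
Reactants: 23 α-ketol acetonide
Product: 24 keto triol (C1–OH, axial C4–OH, equatorial C5–OH; C6–OBn, C7–OBz)
Conditions: TFA/H2O (4:1), 0 °C
Reagents that add atoms: none
Why: Acid hydrolysis of the cis-fused acetonide; cold, short exposure is chosen because the product is a β-hydroxy ketone. Esters, the benzyl ether and all stereocentres are untouched.

Step 15
Reactants: 24 keto triol; 25 benzoyl chloride
Product: 26 6-O-benzyl ether of the target (C5–OBz, C7–OBz, C4–OH, C1–OH)
Conditions: BzCl (1.05 equiv), pyridine, CH2Cl2, −40 °C
Reagents that add atoms: benzoyl chloride, O=C(Cl)c1ccccc1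
Why: Kinetic monoacylation of a cis-1,2-diol at its equatorial hydroxyl (C5) rather than the axial C4 or tertiary C1 hydroxyl, the selectivity known for the 1,2-diol of myo-inositol derivatives. Low temperature and a weak base keep the β-hydroxy ketone from eliminating.

Step 16
Reactants: 26 6-O-benzyl ether of the target
Product: 27 [(1S,2S,3R,4R)-3-(benzoyloxy)-1,2,4-trihydroxy-6-oxocyclohexyl]methyl benzoate (CNP0127041.1)
Conditions: H2 (1 atm), Pd/C, EtOAc, rt
Reagents that add atoms: none
Why: Hydrogenolysis of the benzyl ether under neutral conditions; benzoates, the aliphatic ketone and the stereocentres are unaffected, and the aprotic solvent avoids acyl migration.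

## Compound list

1 | myo-inositol | O[C@H]1[C@@H](O)[C@@H](O)[C@H](O)[C@@H](O)[C@@H]1O | starting material
2 | 2,2-dimethoxypropane | COC(C)(C)OC | starting material
3 | (±)-1,2:4,5-di-O-isopropylidene-myo-inositol (racemate, 1D enantiomer drawn) | CC1(C)O[C@H]2[C@H](O1)[C@@H](O)[C@H]3OC(C)(C)O[C@H]3[C@@H]2O | intermediate
4 | O-phenyl chlorothionoformate | S=C(Cl)Oc1ccccc1 | starting material
5 | (±)-3-O-(phenoxythiocarbonyl)-1,2:4,5-di-O-isopropylidene-myo-inositol (racemate, 1D enantiomer drawn) | CC1(C)O[C@H]2[C@H](O1)[C@@H](OC(=S)Oc4ccccc4)[C@H]3OC(C)(C)O[C@H]3[C@@H]2O | intermediate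
6 | (±)-3-deoxy-1,2:4,5-di-O-isopropylidene-myo-inositol (racemate, 1D enantiomer drawn) | CC1(C)O[C@H]2[C@H](O1)C[C@H]3OC(C)(C)O[C@H]3[C@@H]2O | intermediate
7 | (1S)-(−)-camphanic chloride, (1S,4R)-4,7,7-trimethyl-3-oxo-2-oxabicyclo[2.2.1]heptane-1-carbonyl chloride | ClC(=O)[C@@]12CC[C@@](C)(C(=O)O1)C2(C)C | starting material
8 | 1D-6-O-[(1S)-camphanoyl]-3-deoxy-1,2:4,5-di-O-isopropylidene-myo-inositol | CC1(C)O[C@H]2[C@H](O1)C[C@H]3OC(C)(C)O[C@H]3[C@@H]2OC(=O)[C@@]45CC[C@@](C)(C(=O)O4)C5(C)C | intermediate
9 | 1D-3-deoxy-1,2:4,5-di-O-isopropylidene-myo-inositol (single enantiomer) | CC1(C)O[C@H]2[C@H](O1)C[C@H]3OC(C)(C)O[C@H]3[C@@H]2O | intermediate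
10 | benzyl bromide | BrCc1ccccc1 | starting material
11 | 1D-6-O-benzyl-3-deoxy-1,2:4,5-di-O-isopropylidene-myo-inositol | CC1(C)O[C@H]2[C@H](O1)C[C@H]3OC(C)(C)O[C@H]3[C@@H]2OCc4ccccc4 | intermediate
12 | 1D-6-O-benzyl-3-deoxy-1,2-O-isopropylidene-myo-inositol | O[C@H]1[C@H](O)C[C@H]2OC(C)(C)O[C@H]2[C@@H]1OCc3ccccc3 | intermediate
13 | tert-butyl(chloro)diphenylsilane | CC(C)(C)[Si](Cl)(c1ccccc1)c1ccccc1 | starting material
14 | 1D-6-O-benzyl-4-O-(tert-butyldiphenylsilyl)-3-deoxy-1,2-O-isopropylidene-myo-inositol | O[C@H]1[C@H](O[Si](c3ccccc3)(c4ccccc4)C(C)(C)C)C[C@H]2OC(C)(C)O[C@H]2[C@@H]1OCc5ccccc5 | intermediate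
15 | protected deoxyinosose: 5-ketone of 14 (target C1 carbonyl; C2–OTBDPS and C6–OBn equatorial; C4/C5 acetonide) | O=C1[C@H](O[Si](c3ccccc3)(c4ccccc4)C(C)(C)C)C[C@H]2OC(C)(C)O[C@H]2[C@@H]1OCc5ccccc5 | intermediate
16 | trimethylsulfoxonium iodide | C[S+](C)(C)=O.[I-] | starting material
17 | dimethylsulfoxonium methylide (not isolated) | C[S+](C)(=O)[CH2-] | intermediate
18 | sulfoxonium betaine: C1 alkoxide axial, CH2S(O)Me2 equatorial (not isolated) | C[S+](C)(=O)C[C@@]1([O-])[C@H](O[Si](c2ccccc2)(c3ccccc3)C(C)(C)C)C[C@H]4OC(C)(C)O[C@H]4[C@@H]1OCc5ccccc5 | intermediate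
19 | spiro-epoxide at C1: C7 equatorial, oxirane oxygen axial and cis to O6; C2–OTBDPS, C4/C5 acetonide, C6–OBn | C1O[C@@]12[C@H](O[Si](c3ccccc3)(c4ccccc4)C(C)(C)C)C[C@H]5OC(C)(C)O[C@H]5[C@@H]2OCc6ccccc6 | intermediate
20 | benzoic acid | O=C(O)c1ccccc1 | starting material
21 | C7 benzoate with axial tertiary C1–OH; C2–OTBDPS, C4/C5 acetonide, C6–OBn | O=C(OC[C@@]1(O)[C@H](O[Si](c2ccccc2)(c3ccccc3)C(C)(C)C)C[C@H]4OC(C)(C)O[C@H]4[C@@H]1OCc5ccccc5)c6ccccc6 | intermediate
22 | C1,C2-diol: C7–OBz, equatorial C2–OH cis to axial C1–OH, C4/C5 acetonide, C6–OBn | O=C(OC[C@@]1(O)[C@H](O)C[C@H]2OC(C)(C)O[C@H]2[C@@H]1OCc3ccccc3)c4ccccc4 | intermediate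
23 | α-ketol: C2 ketone, C1–OH, C7–OBz, C4/C5 acetonide, C6–OBn | O=C(OC[C@@]1(O)C(=O)C[C@H]2OC(C)(C)O[C@H]2[C@@H]1OCc3ccccc3)c4ccccc4 | intermediate
24 | keto triol: C2 ketone, C1–OH, axial C4–OH, equatorial C5–OH, C6–OBn, C7–OBz | O=C(OC[C@@]1(O)C(=O)C[C@@H](O)[C@@H](O)[C@@H]1OCc2ccccc2)c3ccccc3 | intermediate
25 | benzoyl chloride | O=C(Cl)c1ccccc1 | starting material
26 | 6-O-benzyl ether of the target: C5–OBz, C7–OBz, C4–OH, C1–OH, C2 ketone | O=C(OC[C@@]1(O)C(=O)C[C@@H](O)[C@@H](OC(=O)c2ccccc2)[C@@H]1OCc3ccccc3)c4ccccc4 | intermediate
27 | [(1S,2S,3R,4R)-3-(benzoyloxy)-1,2,4-trihydroxy-6-oxocyclohexyl]methyl benzoate | O=C(OC[C@@]1(O)C(=O)C[C@@H](O)[C@@H](OC(=O)c2ccccc2)[C@@H]1O)c1ccccc1 | target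

## Step count and risks

Total: 16 steps. Longest linear sequence: 16 steps, from 1.

**Step 10 (key step).** Facial selectivity may be lower than planned if betaine formation on this electron-poor α,α'-dialkoxy ketone is less reversible than assumed, so that some methylene is delivered axially. Enolisation toward C6 with loss of the acetonide oxygen, and slow addition beside the bulky silyl ether, are further risks. The fallback sets out from 15 and gives up the ylide. The bulky Grignard reagent ClMgCH2SiMe2(OiPr), with CeCl3 in THF at −78 °C to suppress enolisation, should add equatorially to give the silylmethyl carbinol F1. Tamao oxidation (H2O2, KF, KHCO3, THF/MeOH) would convert the C–Si bond into the primary alcohol, giving the C1,C7-diol F2. Benzoylation of the primary hydroxyl with 25 and 2,4,6-collidine at −20 °C returns to the route at 21.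

**Step 15.** Acylation of the axial C4 hydroxyl may compete, because it has a methylene neighbour and is less shielded than the axial hydroxyl of an intact inositol. Any C4 ester, or prolonged contact with base, would lead to loss of the C4 oxygen and formation of the enone; the acid exposure of step 14 carries a related dehydration risk. The fallback sets out from 21 and installs the C5 benzoate before the ketone exists. Aqueous AcOH at 60 °C should remove the acetonide with the silyl ether intact, giving the C4,C5-diol F3. Bu2SnO in refluxing toluene followed by 25 should acylate the equatorial oxygen through the stannylene acetal, giving the C5 benzoate F4. 2-Benzyloxy-1-methylpyridinium triflate with MgO in PhCF3 at 85 °C would then benzylate the axial C4 hydroxyl under neutral conditions, giving the C4 benzyl ether F5. HF·pyridine frees the C2 alcohol F6, and IBX oxidises it to the dibenzyl-protected ketone F7. Hydrogenolysis (H2, Pd/C, EtOAc) removes both benzyl ethers and comes back to the route at 27, so the β-oxygenated ketone never meets acid or base.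

**Step 11.** Substitution at C7 may be slow, because the oxirane methylene is neopentylic and flanked by the silyl and benzyl ethers. At higher temperature, ionisation of the tertiary C1–O bond would erode regio- and stereochemistry. The fallback sets out from 19. Bu4NF in THF removes the silyl ether to give the epoxy alcohol F8; a Payne rearrangement is not possible because O2 and the oxirane oxygen are cis. Ti(OiPr)4-mediated opening of this 2,3-epoxy alcohol with 20 in CH2Cl2 should deliver benzoate to the distal carbon C7 and return to the route at 22.

**Step 4.** The two camphanates may co-crystallise or co-elute, making the separation inefficient. The fallback sets out from 6 and uses no covalent auxiliary. The racemate is benzylated as in step 6 to the racemic benzyl ether F9, which is UV-active, and the enantiomers are separated by preparative chromatography on a chiral stationary phase. The 1D enantiomer is 11, where the route is rejoined; its configuration would be assigned by correlation with a small sample prepared through 8, for which even an inefficient separation suffices.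

## Further compounds

F1 | step 10 | silylmethyl carbinol: C1–OH axial, C1–CH2SiMe2(OiPr) equatorial, C2–OTBDPS, C4/C5 acetonide, C6–OBn | CC(C)O[Si](C)(C)C[C@@]1(O)[C@H](O[Si](c2ccccc2)(c3ccccc3)C(C)(C)C)C[C@H]4OC(C)(C)O[C@H]4[C@@H]1OCc5ccccc5
F2 | step 10 | C1,C7-diol: C7–OH primary, C1–OH axial, C2–OTBDPS, C4/C5 acetonide, C6–OBn | OC[C@@]1(O)[C@H](O[Si](c2ccccc2)(c3ccccc3)C(C)(C)C)C[C@H]4OC(C)(C)O[C@H]4[C@@H]1OCc5ccccc5
F3 | step 15 | C4,C5-diol: C7–OBz, C1–OH, C2–OTBDPS, C6–OBn | O=C(OC[C@@]1(O)[C@H](O[Si](c2ccccc2)(c3ccccc3)C(C)(C)C)C[C@@H](O)[C@@H](O)[C@@H]1OCc4ccccc4)c5ccccc5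
F4 | step 15 | C5 benzoate: C7–OBz, C5–OBz, C4–OH, C1–OH, C2–OTBDPS, C6–OBn | O=C(OC[C@@]1(O)[C@H](O[Si](c2ccccc2)(c3ccccc3)C(C)(C)C)C[C@@H](O)[C@@H](OC(=O)c6ccccc6)[C@@H]1OCc4ccccc4)c5ccccc5
F5 | step 15 | C4 benzyl ether: C7–OBz, C5–OBz, C4–OBn, C6–OBn, C1–OH, C2–OTBDPS | O=C(OC[C@@]1(O)[C@H](O[Si](c2ccccc2)(c3ccccc3)C(C)(C)C)C[C@@H](OCc7ccccc7)[C@@H](OC(=O)c6ccccc6)[C@@H]1OCc4ccccc4)c5ccccc5
F6 | step 15 | C2 alcohol: C7–OBz, C5–OBz, C4–OBn, C6–OBn, C1–OH, C2–OH | O=C(OC[C@@]1(O)[C@H](O)C[C@@H](OCc7ccccc7)[C@@H](OC(=O)c6ccccc6)[C@@H]1OCc4ccccc4)c5ccccc5
F7 | step 15 | 4,6-di-O-benzyl ether of the target: C2 ketone, C7–OBz, C5–OBz, C1–OH | O=C(OC[C@@]1(O)C(=O)C[C@@H](OCc7ccccc7)[C@@H](OC(=O)c6ccccc6)[C@@H]1OCc4ccccc4)c5ccccc5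
F8 | step 11 | epoxy alcohol: spiro-epoxide at C1 with free equatorial C2–OH, C4/C5 acetonide, C6–OBn | C1O[C@@]12[C@H](O)C[C@H]3OC(C)(C)O[C@H]3[C@@H]2OCc4ccccc4
F9 | step 4 | (±)-6-O-benzyl-3-deoxy-1,2:4,5-di-O-isopropylidene-myo-inositol (racemate of 11, 1D enantiomer drawn) | CC1(C)O[C@H]2[C@H](O1)C[C@H]3OC(C)(C)O[C@H]3[C@@H]2OCc4ccccc4
A1 | alternative 1 | (1S,2R)-1,2-dihydroxycyclohexa-3,5-diene-1-carboxylic acid | OC(=O)[C@@]1(O)[C@H](O)C=CC=C1
A2 | alternative 1 | benzoic acid | O=C(O)c1ccccc1
A3 | alternative 2 | protected cyclohexanol (C2 carbinol; C1/C6 acetonide, C4–OTBS, C5–OBz, C7–OBz) | O=C(OC[C@@]2(OC3(C)C)[C@H](O)C[C@@H](O[Si](C)(C)C(C)(C)C)[C@@H](OC(=O)c4ccccc4)[C@@H]2O3)c1ccccc1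
A4 | alternative 2 | iodo aldehyde (C2 aldehyde on the dioxolane carbon C1, C3 primary iodide) | O=C(OC[C@]1(C=O)OC(C)(C)O[C@H]1[C@H](OC(=O)c2ccccc2)[C@@H](CI)O[Si](C)(C)C(C)(C)C)c3ccccc3
A5 | alternative 2 | D-mannose (pyranose form) | OC[C@H]1OC(O)[C@@H](O)[C@@H](O)[C@@H]1O
A6 | alternative 3 | cis-fused dioxolane enone | O=C(OC[C@@]2(O[C@H]3C)[C@H](O3)CC(=O)C=C2)c1ccccc1
A7 | alternative 3 | (1-hydroxy-4-oxocyclohexa-2,5-dien-1-yl)methyl benzoate (p-quinol) | O=C(OCC1(O)C=CC(=O)C=C1)c1ccccc1
A8 | alternative 3 | acetaldehyde | CC=O
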